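A small charge, the violet run with 0.0660 M of substrate and 0.00800 M of free catalyst, has to be foreseen from the larger charges before it.

| flask | substrate | free catalyst | time |
|---|---|---|---|
| teal | 0.200 M | 0.0160 M |  |
| green | 0.0800 M | 0.0160 M |  |
| amber | 0.200 M | 0.0320 M |  |
| grey | 0.600 M | 0.0160 M |  |
| violet | 0.0660 M | 0.00800 M | 42 min |

- teal run (time / min: [product] / M): 8.4: 0.0074; 17: 0.0211; 25: 0.0361; 34: 0.0583; 42: 0.0779
- green run (time / min: [product] / M): 8.4: 0.0036; 17: 0.0073; 25: 0.0107; 34: 0.0138; 42: 0.0179
- amber run (time / min: [product] / M): 8.4: 0.0142; 17: 0.0314; 25: 0.0507; 34: 0.0754; 42: 0.0993
- grey run (time / min: [product] / M): 8.4: 0.0392; 17: 0.1375; 25: 0.2978; 34: 0.4695; 42: 0.5510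

(readings scatter by 0.001 M)

- Overall: substrate -> product, with free catalyst as catalyst.
- Constant volume, constant temperature.
- Bound and free are read together.
- An order is taken over about fifteen percent of the charge, up and down.

1. the power of [free catalyst] that the first rate follows, about the charge of the teal run; measure it at two percent of substrate made into product
2. the power of [substrate] that the first rate follows, about the charge of the teal run; measure it at two percent of substrate made into product (one fixed amount of product, the same in the runs compared)
3. the green run starts with 0.120 M less of substrate than the teal run, and with no product. Compared where both hold the same amount of substrate, once fifteen percent of what the green run was charged with has turned into product, is the green run faster, slower or alike (within a tenth)?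
4. product in the violet run at 42 min, as a share of the substrate charged

I compare two rates at one moment. Product forms by a direct path and by a path whose rate grows with product (autocatalysis), so I write, with x the share of the charge turned into product:

rate = a·c(substrate)·(1 + N·x), with N = b·c(substrate charged)/a

Integrated at constant a and b, this gives:

x = (E − 1)/(N + E), with E = exp((1 + N)·a·t)

The grey run's rate per substrate climbs with product across its first readings, and that slope reads b = 0.233 /M/min. The green run's last reading gives an average share of its charge turned of 0.00533 /min, and taking out the product path's part leaves a = 0.00417 /min. At 25 min, the amber run holds 1.40 times the teal run's product from the same substrate charge, so I take a to follow free catalyst to the power 0.490, as a reading.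

For the violet run, a falls to 0.00297 /min. Its handover number, the product path over the direct path per unit of x, is 5.17, which gives x = 15.8%.

Is one number enough? For the teal run at 42 min, it gives 0.0757 M against a reading of 0.0779 M.

At fixed product, the rate in my form is proportional to substrate, so I take the substrate order as one. With the product path counted at two percent turned, I reckon the catalyst order at 0.412. At equal substrate, the green run runs at 0.200 of the teal rate, so it is slower.

The forecast gives a catalyst order of 0.82, a substrate order of 0.85, the green run slower and the violet run at 12%, taking the direct path as “roughly first order in catalyst”, where I read a lower power.

The violet run gives 16.5%, the substrate order is 0.99, and the green run comes out slower, at 0.21 of the teal rate where both hold the same substrate.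

    2 free catalyst ⇌ catalyst dimer, settled at all times (787.0 /M)
    free catalyst + substrate → product + free catalyst (1.638 /M/min)
    free catalyst + substrate ⇌ idle catalyst-substrate complex, settled at all times (2.060 /M)
    substrate + product → 2 product (0.2292 /M/min)

The amber run, at twice the teal run's catalyst, runs 1.4 times the teal rate at equal product, and the catalyst order comes to 0.47. At its share at 42 min, my handover number puts the violet run's product path at 0.853 of its direct path. The grey run, whose first readings gave b, has a handover number of 33.5, so setting x to 0.5 gives a half time of 24.8 min, and the grey run reaches half at 25.1 min.

(All runs were computed for substances that don't exist; scatter was added.)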